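A direct plan would join two finished arenes: 6-fluoro-3-formyl-2-methoxybenzoic acid A1 and 2,6-dibromo-4-methylphenol A2 would give diaryl ether A3 by nucleophilic aromatic substitution. An isobutyl nucleophile would then be added enantioselectively to the aldehyde to give carbinol A4, one bromine would be exchanged for a formyl group to give bromo aldehyde A5 and the other for hydroxyl. Its weakest steps would be:
- the catalytic enantioselective isobutyl addition, because racemic background addition to a carboxylate-bearing aldehyde would erode selectivity;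
- the formylation through exchange of one of two equivalent C–Br bonds, because it would have to stop cleanly on a polyanion;
- the hydroxylation of the last hindered C–Br bond beside a free aldehyde, because no mild general method covers it.

The route rests on building ring A instead of joining two arenes. The four contiguous substituents of ring A (aryloxy at C6, carboxyl carbon at C1, oxygen at C2, carbinol side chain at C3) map onto a Danheiser benzannulation between an aryloxyacetylene, which carries the complete ring B on its oxygen, and a vinylketene bearing the (S)-carbinol of methyl L-leucate. One operation would form three ring C–C bonds, close ring A and create the diaryl ether with fixed regiochemistry; the single free ortho position of the new phenol then takes the carboxyl carbon. Because the stereocentre is bought and ring B arrives with its hydroxyl and formyl groups, no enantioselective addition, bromine desymmetrisation or aryl halide hydroxylation remains.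

Key step: step 9

Remark: compounds 1 and 7 are taken as catalogue compounds; no bond to the carbinol carbon is made or broken, so its (S) descriptor holds throughout. TBS = tert-butyldimethylsilyl, MOM = methoxymethyl, ArB–O = the 2-(1,3-dioxolan-2-yl)-6-(methoxymethoxy)-4-methylphenoxy group.

Step 1
Reactants: 1 methyl (2S)-2-hydroxy-4-methylpentanoate
Product: 2 methyl (2S)-2-(TBS-oxy)-4-methylpentanoate
Conditions: t-BuMe2SiCl (1.2 equiv), imidazole (2.5 equiv), DMF, 23 °C
Reagents that add atoms: tert-butyldimethylsilyl chloride CC(C)(C)[Si](C)(C)Cl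
Why: Imidazole-promoted silyl ether formation masks the secondary alcohol without touching the stereocentre.

Step 2
Reactants: 2 methyl (2S)-2-(TBS-oxy)-4-methylpentanoate
Product: 4 (3E,5S)-5-(TBS-oxy)-7-methyloct-3-en-2-one, via aldehyde 3 (not isolated)
Conditions: i-Bu2AlH (1.05 equiv), CH2Cl2, −78 °C; then Ph3P=CHC(O)CH3 (1.5 equiv), −78 to 23 °C; aq. potassium sodium tartrate
Reagents that add atoms: 1-(triphenylphosphoranylidene)propan-2-one CC(=O)C=P(c1ccccc1)(c1ccccc1)c1ccccc1
Why: In this one-pot partial ester reduction and Wittig olefination the aluminium hemiacetal should release the α-silyloxy aldehyde only as the stabilised ylide captures it, which gives the (E)-enone and leaves the adjacent centre no time to epimerise.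

Step 3
Reactants: 4 (3E,5S)-5-(TBS-oxy)-7-methyloct-3-en-2-one
Product: 6 (3E,5S)-5-(TBS-oxy)-1-diazo-7-methyloct-3-en-2-one, via trifluoroacetyl diketone 5 (not isolated)
Conditions: LiN(SiMe3)2 (1.1 equiv), THF, −78 °C; CF3CO2CH2CF3 (1.2 equiv); cold 1 M HCl work-up; then MeSO2N3 (1.5 equiv), Et3N (1.5 equiv), H2O (1 equiv), MeCN, 23 °C
Reagents that add atoms: methanesulfonyl azide CS(=O)(=O)N=[N+]=[N-]
Why: In this detrifluoroacetylative diazo transfer, kinetic deprotonation takes the methyl position, Claisen trifluoroacetylation activates it and the sulfonyl azide delivers N2 with loss of the trifluoroacetyl group, the γ-stereocentre being untouched.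

Step 4
Reactants: 7 2-hydroxy-3-methoxy-5-methylbenzaldehyde
Product: 8 2,3-dihydroxy-5-methylbenzaldehyde
Conditions: BBr3 (2 equiv), CH2Cl2, −78 to 0 °C; H2O
Reagents that add atoms: none
Why: Lewis acid cleavage of the aryl methyl ether with BBr3 should free the catechol and leave the aldehyde intact after hydrolysis of the aryloxyborane.

Step 5
Reactants: 8 2,3-dihydroxy-5-methylbenzaldehyde
Product: 9 2-hydroxy-3-(methoxymethoxy)-5-methylbenzaldehyde
Conditions: NaH (2.2 equiv), DMF, 0 °C; CH3OCH2Cl (1.05 equiv), 0 to 23 °C; aq. NH4Cl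
Reagents that add atoms: chloromethyl methyl ether COCCl
Why: In this regioselective O-alkylation of the dianion the 3-phenoxide is the more nucleophilic oxygen, because the 2-phenoxide is delocalised into and chelated by the formyl group.

Step 6
Reactants: 9 2-hydroxy-3-(methoxymethoxy)-5-methylbenzaldehyde
Product: 10 2-{[(E)-1,2-dichloroethenyl]oxy}-3-(methoxymethoxy)-5-methylbenzaldehyde
Conditions: Cl2C=CHCl (2 equiv), K2CO3 (2 equiv), DMF, 70 °C
Reagents that add atoms: trichloroethylene ClC=C(Cl)Cl
Why: Base-mediated anti addition of the phenoxide to dichloroacetylene generated in situ from trichloroethylene should give the (E)-1,2-dichlorovinyl ether.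

Step 7
Reactants: 10 2-{[(E)-1,2-dichloroethenyl]oxy}-3-(methoxymethoxy)-5-methylbenzaldehyde
Product: 11 2-[2-{[(E)-1,2-dichloroethenyl]oxy}-3-(methoxymethoxy)-5-methylphenyl]-1,3-dioxolane
Conditions: Me3SiOCH2CH2OSiMe3 (1.5 equiv), Me3SiOTf (5 mol %), CH2Cl2, −78 to −30 °C; pyridine quench
Reagents that add atoms: 1,2-bis(trimethylsilyloxy)ethane C[Si](C)(C)OCCO[Si](C)(C)C
Why: Noyori acetalisation under aprotic silyl triflate catalysis at low temperature masks the aldehyde against the organolithium step while sparing the aryl MOM ether.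

Step 8
Reactants: 11 2-[2-{[(E)-1,2-dichloroethenyl]oxy}-3-(methoxymethoxy)-5-methylphenyl]-1,3-dioxolane
Product: 14 2-[2-(ethynyloxy)-3-(methoxymethoxy)-5-methylphenyl]-1,3-dioxolane, via chloroalkynyl ether 12 (not isolated), via lithium acetylide 13 (not isolated)
Conditions: n-BuLi (2.2 equiv), THF, −78 to −40 °C; H2O, −78 °C
Reagents that add atoms: none
Why: Dehydrochlorination followed by chlorine–lithium exchange, the standard dichlorovinyl ether route to alkynyl ethers, gives the acetylide, which is protonated on quenching, and at −78 °C the acetal and MOM groups should not direct competing ring lithiation.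

Step 9
Reactants: 6 (3E,5S)-5-(TBS-oxy)-1-diazo-7-methyloct-3-en-2-one; 14 2-[2-(ethynyloxy)-3-(methoxymethoxy)-5-methylphenyl]-1,3-dioxolane
Product: 19 5-(ArB–O)-2-[(1S)-1-(TBS-oxy)-3-methylbutyl]phenol, via vinylketene 15 (not isolated), via vinylcyclobutenone 16 (not isolated), via dienylketene 17 (not isolated), via cyclohexadienone 18 (not isolated)
Conditions: 6 (1.0 equiv), 14 (1.3 equiv), ClCH2CH2Cl, hν (Pyrex-filtered Hg lamp, 300–350 nm), 23 °C; then 80 °C in the dark
Reagents that add atoms: none
Why: This is a Danheiser benzannulation in its diazo ketone form: light-induced Wolff rearrangement of 6 gives vinylketene 15, the nucleophilic CH terminus of alkynyl ether 14 adds to the ketene carbon in a regiospecific [2+2] cycloaddition to cyclobutenone 16, and 4π-electrocyclic opening to dienylketene 17, 6π-electrocyclic closure to 18 and tautomerisation give phenol 19. The closest known reactions are the benzannulations of alkoxy- and siloxyalkynes with vinylketenes made from α-diazo enones, here applied to an aryl alkynyl ether. Ring A is closed by the 6π electrocyclisation (six-membered, all carbon) after the [2+2] step has joined the two components, so that bonds C1–C2, C5–C6 and C2–C3 of ring A are new and the ether oxygen, fixed to the alkyne from the start, ends on C6. No lasting stereocentre is formed (C4 of 16 and the sp3 ring carbon of 18 are lost on aromatisation), and the (S)-carbinol carbon lies outside the reacting π system and is carried through unchanged. The step needs one orientation of the alkyne, which the oxygen lone pair secures by making the unsubstituted alkyne carbon the nucleophile toward the ketene carbonyl carbon, and it needs the ketene to be trapped before it dimerises or acylates the product, which the electron-rich alkyne in excess should secure.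

Step 10
Reactants: 19 5-(ArB–O)-2-[(1S)-1-(TBS-oxy)-3-methylbutyl]phenol
Product: 21 6-(ArB–O)-2-hydroxy-3-[(1S)-1-(TBS-oxy)-3-methylbutyl]benzaldehyde, via hydroxymethylphenol 20 (not isolated)
Conditions: MgCl2 (3 equiv), Et3N (6 equiv), (CH2O)n (8 equiv), MeCN, 80 °C; pH 5 citrate work-up
Reagents that add atoms: paraformaldehyde (as formaldehyde) C=O
Why: In this magnesium-mediated ortho-formylation of a phenol (Casnati–Skattebøl) the magnesium phenoxide delivers formaldehyde to the only free ortho position, between the hydroxyl and the aryloxy group, and a second formaldehyde oxidises the hydroxymethyl intermediate by hydride transfer.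

Step 11
Reactants: 21 6-(ArB–O)-2-hydroxy-3-[(1S)-1-(TBS-oxy)-3-methylbutyl]benzaldehyde
Product: 22 6-(ArB–O)-2-methoxy-3-[(1S)-1-(TBS-oxy)-3-methylbutyl]benzaldehyde
Conditions: CH3I (3 equiv), K2CO3 (3 equiv), DMF, 40 °C
Reagents that add atoms: iodomethane CI
Why: Williamson O-methylation of the hydrogen-bonded phenol should be clean because no other acidic O–H is present.

Step 12
Reactants: 22 6-(ArB–O)-2-methoxy-3-[(1S)-1-(TBS-oxy)-3-methylbutyl]benzaldehyde
Product: 23 6-(ArB–O)-2-methoxy-3-[(1S)-1-(TBS-oxy)-3-methylbutyl]benzoic acid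
Conditions: NaClO2 (3 equiv), NaH2PO4 (3 equiv), 2-methyl-2-butene (20 equiv), t-BuOH/THF/H2O, 0 to 23 °C
Reagents that add atoms: sodium chlorite [Na+].[O-]Cl=O
Why: Pinnick oxidation converts the hindered aryl aldehyde into the acid under buffered conditions in which the cyclic acetal should keep the ring B aldehyde out of reach of chlorite while the alkene scavenges hypochlorous acid.

Step 13
Reactants: 23 6-(ArB–O)-2-methoxy-3-[(1S)-1-(TBS-oxy)-3-methylbutyl]benzoic acid
Product: 24 tenellic acid B
Conditions: 2 M HCl (aq.)/THF 1:2, 35 °C; extraction at pH 3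
Reagents that add atoms: water O
Why: Acid-catalysed hydrolysis removes the dioxolane, the aryl MOM ether and the silyl ether together, and the benzylic carbinol should resist ionisation in dilute acid because its ring carries a meta carboxyl group and its ortho methoxy group is twisted out of conjugation, so the (S) centre should be retained.

Compound list
1 | methyl (2S)-2-hydroxy-4-methylpentanoate | CC(C)C[C@H](O)C(=O)OC | starting material
2 | methyl (2S)-2-{[tert-butyl(dimethyl)silyl]oxy}-4-methylpentanoate | CC(C)C[C@H](O[Si](C)(C)C(C)(C)C)C(=O)OC | intermediate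
3 | (2S)-2-{[tert-butyl(dimethyl)silyl]oxy}-4-methylpentanal | CC(C)C[C@H](O[Si](C)(C)C(C)(C)C)C=O | intermediate
4 | (3E,5S)-5-{[tert-butyl(dimethyl)silyl]oxy}-7-methyloct-3-en-2-one | CC(C)C[C@H](O[Si](C)(C)C(C)(C)C)/C=C/C(C)=O | intermediate
5 | (5E,7S)-7-{[tert-butyl(dimethyl)silyl]oxy}-1,1,1-trifluoro-9-methyldec-5-ene-2,4-dione | CC(C)C[C@H](O[Si](C)(C)C(C)(C)C)/C=C/C(=O)CC(=O)C(F)(F)F | intermediate
6 | (3E,5S)-5-{[tert-butyl(dimethyl)silyl]oxy}-1-diazo-7-methyloct-3-en-2-one | CC(C)C[C@H](O[Si](C)(C)C(C)(C)C)/C=C/C(=O)C=[N+]=[N-] | intermediate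
7 | 2-hydroxy-3-methoxy-5-methylbenzaldehyde | COc1cc(C)cc(C=O)c1O | starting material
8 | 2,3-dihydroxy-5-methylbenzaldehyde | Cc1cc(O)c(O)c(C=O)c1 | intermediate
9 | 2-hydroxy-3-(methoxymethoxy)-5-methylbenzaldehyde | COCOc1cc(C)cc(C=O)c1O | intermediate
10 | 2-{[(E)-1,2-dichloroethenyl]oxy}-3-(methoxymethoxy)-5-methylbenzaldehyde | COCOc1cc(C)cc(C=O)c1O/C(Cl)=C\Cl | intermediate
11 | 2-[2-{[(E)-1,2-dichloroethenyl]oxy}-3-(methoxymethoxy)-5-methylphenyl]-1,3-dioxolane | COCOc1cc(C)cc(C2OCCO2)c1O/C(Cl)=C\Cl | intermediate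
12 | 2-[2-(chloroethynyloxy)-3-(methoxymethoxy)-5-methylphenyl]-1,3-dioxolane | COCOc1cc(C)cc(C2OCCO2)c1OC#CCl | intermediate
13 | lithium [2-(1,3-dioxolan-2-yl)-6-(methoxymethoxy)-4-methylphenoxy]acetylide | COCOc1cc(C)cc(C2OCCO2)c1OC#C[Li] | intermediate
14 | 2-[2-(ethynyloxy)-3-(methoxymethoxy)-5-methylphenyl]-1,3-dioxolane | COCOc1cc(C)cc(C2OCCO2)c1OC#C | intermediate
15 | (3E,5S)-5-{[tert-butyl(dimethyl)silyl]oxy}-7-methylocta-1,3-dien-1-one (vinylketene) | CC(C)C[C@H](O[Si](C)(C)C(C)(C)C)/C=C/C=C=O | intermediate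
16 | 3-(ArB–O)-4-[(1E,3S)-3-(TBS-oxy)-5-methylhex-1-en-1-yl]cyclobut-2-en-1-one (ring carbon C4 unassigned) | CC(C)C[C@H](O[Si](C)(C)C(C)(C)C)/C=C/C1C(=O)C=C1Oc2c(OCOC)cc(C)cc2C3OCCO3 | intermediate
17 | (3E,5E,7S)-3-(ArB–O)-7-(TBS-oxy)-9-methyldeca-1,3,5-trien-1-one (C2 and C5 cis about C3=C4) | CC(C)C[C@H](O[Si](C)(C)C(C)(C)C)/C=C/C=C(\C=C=O)Oc1c(OCOC)cc(C)cc1C2OCCO2 | intermediate
18 | 3-(ArB–O)-6-[(1S)-1-(TBS-oxy)-3-methylbutyl]cyclohexa-2,4-dien-1-one (ring carbon C6 unassigned) | CC(C)C[C@H](O[Si](C)(C)C(C)(C)C)C1C=CC(Oc2c(OCOC)cc(C)cc2C3OCCO3)=CC1=O | intermediate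
19 | 5-[2-(1,3-dioxolan-2-yl)-6-(methoxymethoxy)-4-methylphenoxy]-2-[(1S)-1-{[tert-butyl(dimethyl)silyl]oxy}-3-methylbutyl]phenol | CC(C)C[C@H](O[Si](C)(C)C(C)(C)C)c1ccc(Oc2c(OCOC)cc(C)cc2C3OCCO3)cc1O | intermediate
20 | 3-[2-(1,3-dioxolan-2-yl)-6-(methoxymethoxy)-4-methylphenoxy]-6-[(1S)-1-{[tert-butyl(dimethyl)silyl]oxy}-3-methylbutyl]-2-(hydroxymethyl)phenol | CC(C)C[C@H](O[Si](C)(C)C(C)(C)C)c1ccc(Oc2c(OCOC)cc(C)cc2C3OCCO3)c(CO)c1O | intermediate
21 | 6-[2-(1,3-dioxolan-2-yl)-6-(methoxymethoxy)-4-methylphenoxy]-3-[(1S)-1-{[tert-butyl(dimethyl)silyl]oxy}-3-methylbutyl]-2-hydroxybenzaldehyde | CC(C)C[C@H](O[Si](C)(C)C(C)(C)C)c1ccc(Oc2c(OCOC)cc(C)cc2C3OCCO3)c(C=O)c1O | intermediate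
22 | 6-[2-(1,3-dioxolan-2-yl)-6-(methoxymethoxy)-4-methylphenoxy]-3-[(1S)-1-{[tert-butyl(dimethyl)silyl]oxy}-3-methylbutyl]-2-methoxybenzaldehyde | CC(C)C[C@H](O[Si](C)(C)C(C)(C)C)c1ccc(Oc2c(OCOC)cc(C)cc2C3OCCO3)c(C=O)c1OC | intermediate
23 | 6-[2-(1,3-dioxolan-2-yl)-6-(methoxymethoxy)-4-methylphenoxy]-3-[(1S)-1-{[tert-butyl(dimethyl)silyl]oxy}-3-methylbutyl]-2-methoxybenzoic acid | CC(C)C[C@H](O[Si](C)(C)C(C)(C)C)c1ccc(Oc2c(OCOC)cc(C)cc2C3OCCO3)c(C(=O)O)c1OC | intermediate
24 | tenellic acid B: 6-(2-formyl-6-hydroxy-4-methylphenoxy)-3-[(1S)-1-hydroxy-3-methylbutyl]-2-methoxybenzoic acid | COc1c([C@@H](O)CC(C)C)ccc(Oc2c(O)cc(C)cc2C=O)c1C(=O)O | target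

Total step count: 13. Longest linear sequence: 10 steps (steps 4 to 13); the diazo ketone branch (steps 1 to 3) joins at step 9.

Steps most likely to fail

Step 9 (key step). The aryloxyalkyne may engage the vinylketene too slowly, so that the ketene dimerises or acylates the phenol already formed, or the alkynyl ether may be consumed under irradiation. The fallback would set out from 9 and return at 22, making the ether bond by nucleophilic aromatic substitution instead of ring construction. Aldehyde 9 would be acetalised (ethylene glycol, HC(OEt)3, catalytic Bu4NBr3) to 2-(1,3-dioxolan-2-yl)-6-(methoxymethoxy)-4-methylphenol F1 as the nucleophile. Separately, 4-fluoro-2-methoxybenzonitrile F2 would take isobutylmagnesium bromide and, after acid hydrolysis of the imine, give 1-(4-fluoro-2-methoxyphenyl)-3-methylbutan-1-one F3 as the ketone. Corey–Bakshi–Shibata reduction of F3 with (R)-2-methyl-CBS-oxazaborolidine and BH3·SMe2 would give (1S)-1-(4-fluoro-2-methoxyphenyl)-3-methylbutan-1-ol F4 and silylation of F4 (t-BuMe2SiCl, imidazole) would give tert-butyl{[(1S)-1-(4-fluoro-2-methoxyphenyl)-3-methylbutyl]oxy}dimethylsilane F5 as the lithiation substrate. Lithiation of F5 between fluorine and methoxy (s-BuLi, TMEDA, −78 °C) and a DMF quench would give 6-fluoro-2-methoxy-3-[(1S)-1-(TBS-oxy)-3-methylbutyl]benzaldehyde F6 as the electrophile. Phenol F1 and fluoroarene F6 (K2CO3, DMF, 90 °C; the fluoride is ortho to the formyl group) would then give 22.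

Step 8. Excess butyllithium may metalate the ring next to the MOM or acetal group, and the terminal aryloxyalkyne may oligomerise on concentration. The fallback would set out from 11 and return at 21, carrying the alkyne as an internal, storable alkynyl ether that already holds the carboxyl carbon. Acetylide 13 would be generated from 11 with exactly two equivalents of n-BuLi, transmetalated with MgBr2·OEt2 and treated with triethyl orthoformate to give 2-{2-[(3,3-diethoxyprop-1-yn-1-yl)oxy]-3-(methoxymethoxy)-5-methylphenyl}-1,3-dioxolane F7 as the alkyne partner. The benzannulation of F7 with 6 under the conditions of step 9 would give 3-(ArB–O)-2-(diethoxymethyl)-6-[(1S)-1-(TBS-oxy)-3-methylbutyl]phenol F8 with the carboxyl carbon in place. Hydrolysis of the acyclic acetal of F8 on moist silica gel would give 21 without the separate formylation.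

Step 13. Protic acid strong enough to cleave the aryl MOM ether may ionise the electron-rich benzylic carbinol, with racemisation or chloride formation. The fallback would set out from 23 and return at 24 by a stepwise unmasking that avoids protic acid. Me3SiOTf and 2,2'-bipyridyl in CH2Cl2 at 0 °C, followed by water, would cleave the aryl MOM ether and the dioxolane while keeping the silyl ether, giving 6-(2-formyl-6-hydroxy-4-methylphenoxy)-3-[(1S)-1-(TBS-oxy)-3-methylbutyl]-2-methoxybenzoic acid F9 as an isolable intermediate. Buffered fluoride (Bu4NF, AcOH, THF) would then free the carbinol of F9 to give 24.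

Further compounds
F1 | step 9 | 2-(1,3-dioxolan-2-yl)-6-(methoxymethoxy)-4-methylphenol | COCOc1cc(C)cc(C2OCCO2)c1O
F2 | step 9 | 4-fluoro-2-methoxybenzonitrile | COc1cc(F)ccc1C#N
F3 | step 9 | 1-(4-fluoro-2-methoxyphenyl)-3-methylbutan-1-one | COc1cc(F)ccc1C(=O)CC(C)C
F4 | step 9 | (1S)-1-(4-fluoro-2-methoxyphenyl)-3-methylbutan-1-ol | CC(C)C[C@H](O)c1ccc(F)cc1OC
F5 | step 9 | tert-butyl{[(1S)-1-(4-fluoro-2-methoxyphenyl)-3-methylbutyl]oxy}dimethylsilane | CC(C)C[C@H](O[Si](C)(C)C(C)(C)C)c1ccc(F)cc1OC
F6 | step 9 | 6-fluoro-2-methoxy-3-[(1S)-1-{[tert-butyl(dimethyl)silyl]oxy}-3-methylbutyl]benzaldehyde | CC(C)C[C@H](O[Si](C)(C)C(C)(C)C)c1ccc(F)c(C=O)c1OC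
F7 | step 8 | 2-{2-[(3,3-diethoxyprop-1-yn-1-yl)oxy]-3-(methoxymethoxy)-5-methylphenyl}-1,3-dioxolane | COCOc1cc(C)cc(C2OCCO2)c1OC#CC(OCC)OCC
F8 | step 8 | 3-[2-(1,3-dioxolan-2-yl)-6-(methoxymethoxy)-4-methylphenoxy]-2-(diethoxymethyl)-6-[(1S)-1-{[tert-butyl(dimethyl)silyl]oxy}-3-methylbutyl]phenol | CC(C)C[C@H](O[Si](C)(C)C(C)(C)C)c1ccc(Oc2c(OCOC)cc(C)cc2C3OCCO3)c(C(OCC)OCC)c1O
F9 | step 13 | 6-(2-formyl-6-hydroxy-4-methylphenoxy)-3-[(1S)-1-{[tert-butyl(dimethyl)silyl]oxy}-3-methylbutyl]-2-methoxybenzoic acid | CC(C)C[C@H](O[Si](C)(C)C(C)(C)C)c1ccc(Oc2c(O)cc(C)cc2C=O)c(C(=O)O)c1OC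
A1 | direct plan | 6-fluoro-3-formyl-2-methoxybenzoic acid | COc1c(C=O)ccc(F)c1C(=O)O
A2 | direct plan | 2,6-dibromo-4-methylphenol | Cc1cc(Br)c(O)c(Br)c1
A3 | direct plan | 6-(2,6-dibromo-4-methylphenoxy)-3-formyl-2-methoxybenzoic acid | COc1c(C=O)ccc(Oc2c(Br)cc(C)cc2Br)c1C(=O)O
A4 | direct plan | 6-(2,6-dibromo-4-methylphenoxy)-3-[(1S)-1-hydroxy-3-methylbutyl]-2-methoxybenzoic acid | COc1c([C@@H](O)CC(C)C)ccc(Oc2c(Br)cc(C)cc2Br)c1C(=O)O
A5 | direct plan | 6-(2-bromo-6-formyl-4-methylphenoxy)-3-[(1S)-1-hydroxy-3-methylbutyl]-2-methoxybenzoic acid | COc1c([C@@H](O)CC(C)C)ccc(Oc2c(Br)cc(C)cc2C=O)c1C(=O)O
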